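The five-membered ring B of the indenone (C1, C2, C3, C3a, C7a) is disconnected at C1–C7a and C3–C3a. This exploits benzene ring A, whose C7 methyl and C4 formyl are para to each other and leave only the neighbouring positions C7a and C3a to be bridged. In one AlCl3-mediated operation, 4-bromotoluene is acylated beside its methyl group and ring B is closed by Nazarov cyclisation beside bromine, which stands in for the aldehyde. The precursor is an α-(guaiazulen-3-yl)crotonyl chloride, made from guaiazulene by carbenoid C3–H alkylation and aldol condensation. Dehydrogenation and carbonylative formylation finish the target.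

Key step: step 5

Remark: guaiazulene numbering (C1 methyl, C3 free CH, C4 methyl, C7 isopropyl) is used throughout, so "guaiazulen-3-yl" is 5-isopropyl-3,8-dimethylazulen-1-yl; the target has no stereocentre, so indanone 12 is made as a racemate, and alkenes 7 to 9 are drawn as E because either alkene geometry converges at step 5.

Step 1
Reactants: 1 guaiazulene; 2 ethyl diazoacetate
Product: 3 ethyl 2-(guaiazulen-3-yl)acetate
Conditions: Cu(acac)2 (5 mol %), 2 added slowly (1.5 equiv), 1,2-dichloroethane, 70 °C
Reagents that add atoms: none
Why: Copper-carbenoid C–H alkylation of an electron-rich arene, in which the electrophilic copper carbene from 2 is attacked by C3, the only unsubstituted nucleophilic five-ring carbon of 1 (C1 carries a methyl group), and proton transfer in the zwitterion gives the arylacetate, a reaction type established for azulenes and diazoacetates.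

Step 2
Reactants: 3 ethyl 2-(guaiazulen-3-yl)acetate; 4 acetaldehyde
Product: 7 ethyl (E)-2-(guaiazulen-3-yl)but-2-enoate, via lithium aldolate 5 (not isolated), via β-mesyloxy ester 6 (not isolated)
Conditions: LiN(SiMe3)2, THF, −78 °C; then 4; then MsCl, −78 to 0 °C; then DBU, 0 °C to rt
Reagents that add atoms: none
Why: Aldol condensation run as addition, mesylation and E1cB elimination, in which the amide base removes the ester α-proton in preference to the less acidic C4-methyl protons at −78 °C, the aldolate is trapped before retro-aldol can set in, and elimination should give the conjugated alkene with methyl trans to the ester (E), the two transient stereocentres being destroyed.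

Step 3
Reactants: 7 ethyl (E)-2-(guaiazulen-3-yl)but-2-enoate
Product: 8 (E)-2-(guaiazulen-3-yl)but-2-enoic acid
Conditions: LiOH, THF/MeOH/H2O, 50 °C; then 1 M HCl to pH 3
Reagents that add atoms: lithium hydroxide, [Li+].[OH-]
Why: Ester saponification, in which the conjugated acrylate is the thermodynamic alkene isomer under base and the brief, dilute acidification only protonates the azulene reversibly.

Step 4
Reactants: 8 (E)-2-(guaiazulen-3-yl)but-2-enoic acid
Product: 9 (E)-2-(guaiazulen-3-yl)but-2-enoyl chloride
Conditions: 1-chloro-N,N,2-trimethylprop-1-en-1-amine, CH2Cl2, 0 °C to rt; used crude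
Reagents that add atoms: 1-chloro-N,N,2-trimethylprop-1-en-1-amine, CC(C)=C(Cl)N(C)C
Why: Acid chloride formation with an α-chloroenamine runs under neutral conditions through an acyloxyiminium ion and releases only an amide, which spares the azulene from HCl and from chlorocarbonyl electrophiles.

Step 5
Reactants: 9 (E)-2-(guaiazulen-3-yl)but-2-enoyl chloride; 10 4-bromotoluene
Product: 12 rac-trans-4-bromo-2-(guaiazulen-3-yl)-3,7-dimethylindan-1-one, via aryl vinyl ketone 11 (not isolated)
Conditions: AlCl3 (3 equiv), 10 (4 equiv), 1,2-dichloroethane, 0 to 50 °C; ice/1 M HCl work-up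
Reagents that add atoms: none
Why: AlCl3 ionises 9 to an acylium ion that substitutes 10 at the CH beside the methyl group (Friedel–Crafts acylation, C1–C7a), and the AlCl3-bound ketone 11 so formed is an oxygen-substituted pentadienyl cation. Ring B then closes by conrotatory 4π electrocyclisation (Nazarov cyclisation) onto the only free ortho carbon of 11, the one flanked by bromine (C3–C3a), after which loss of the ring proton restores ring A and leaves an aluminium enolate. The closest known reaction type is the one-pot acylation–Nazarov annulation of arenes with α,β-unsaturated acid chlorides to 1-indanones. C3 is created in the electrocyclisation without facial bias (racemate) and C2 on protonation of the enolate, the trans arrangement being thermodynamic because the acidic C2–H equilibrates through the enol until methyl and azulenyl lie on opposite faces. The step needs acylation beside methyl and not beside bromine, which the activating, ortho-directing methyl group secures against the deactivating halogen, while the azulene cannot compete because its nucleophilic C1 and C3 are substituted and it rests as a protonated or AlCl3-bound species until work-up. The α-azulenyl group stabilises the oxyallyl cation produced on closure, which should ease attack on the halogen-flanked carbon.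

Step 6
Reactants: 12 rac-trans-4-bromo-2-(guaiazulen-3-yl)-3,7-dimethylindan-1-one
Product: 13 rac-{[7-bromo-2-(guaiazulen-3-yl)-1,4-dimethyl-1H-inden-3-yl]oxy}trimethylsilane
Conditions: TMSOTf, Et3N, CH2Cl2, 0 °C
Reagents that add atoms: trimethylsilyl trifluoromethanesulfonate, C[Si](C)(C)OS(=O)(=O)C(F)(F)F
Why: Soft enolisation, in which the ketone has a single α-hydrogen (C2–H, acidified by the azulenyl group and by conjugation of the resulting enol ether with ring A), so O-silylation should give one regioisomeric silyl enol ether and removes the C2 stereocentre.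

Step 7
Reactants: 13 rac-{[7-bromo-2-(guaiazulen-3-yl)-1,4-dimethyl-1H-inden-3-yl]oxy}trimethylsilane
Product: 14 4-bromo-2-(guaiazulen-3-yl)-3,7-dimethyl-1H-inden-1-one
Conditions: Pd(OAc)2 (1.1 equiv), MeCN, rt to 40 °C
Reagents that add atoms: none
Why: Saegusa–Ito oxidation, in which the silyl enol ether transmetalates to a divalent palladium enolate bound at C2 on the face away from the C3 methyl group, so that palladium is syn to C3–H and β-hydride elimination forms the C2=C3 bond, releasing zerovalent palladium and erasing the last stereocentre.

Step 8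
Reactants: 14 4-bromo-2-(guaiazulen-3-yl)-3,7-dimethyl-1H-inden-1-one
Product: 15 2-(guaiazulen-3-yl)-3,7-dimethyl-1-oxo-1H-indene-4-carbaldehyde
Conditions: CO/H2 (1:1, 5 bar), Pd(OAc)2 (1 mol %), nBuPAd2 (3 mol %), TMEDA, toluene, 100 °C
Reagents that add atoms: carbon monoxide, [C-]#[O+]
Why: Palladium-catalysed reductive carbonylation (formylation) of an aryl bromide, in which oxidative addition at C4–Br, CO insertion to the acylpalladium species and hydrogenolysis by H2 with the amine taking up HBr give the aldehyde, while the ketone, the tetrasubstituted enone and the azulene should be untouched under these non-acidic conditions.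

Compound list
1 | guaiazulene (7-isopropyl-1,4-dimethylazulene) | CC(C)c1ccc(C)c2ccc(C)c2c1 | starting material
2 | ethyl diazoacetate | CCOC(=O)C=[N+]=[N-] | starting material
3 | ethyl 2-(guaiazulen-3-yl)acetate | CCOC(=O)Cc1cc(C)c2cc(C(C)C)ccc(C)c1-2 | intermediate
4 | acetaldehyde | CC=O | starting material
5 | lithium alkoxide of ethyl 2-(guaiazulen-3-yl)-3-hydroxybutanoate (diastereomer mixture, stereocentres not defined; not isolated) | CCOC(=O)C(C(C)[O-])c1cc(C)c2cc(C(C)C)ccc(C)c1-2.[Li+] | intermediate
6 | ethyl 2-(guaiazulen-3-yl)-3-(methylsulfonyloxy)butanoate (diastereomer mixture, stereocentres not defined; not isolated) | CCOC(=O)C(C(C)OS(C)(=O)=O)c1cc(C)c2cc(C(C)C)ccc(C)c1-2 | intermediate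
7 | ethyl (E)-2-(guaiazulen-3-yl)but-2-enoate (methyl trans to the ester) | C/C=C(/C(=O)OCC)c1cc(C)c2cc(C(C)C)ccc(C)c1-2 | intermediate
8 | (E)-2-(guaiazulen-3-yl)but-2-enoic acid | C/C=C(/C(=O)O)c1cc(C)c2cc(C(C)C)ccc(C)c1-2 | intermediate
9 | (E)-2-(guaiazulen-3-yl)but-2-enoyl chloride | C/C=C(/C(=O)Cl)c1cc(C)c2cc(C(C)C)ccc(C)c1-2 | intermediate
10 | 4-bromotoluene | Cc1ccc(Br)cc1 | starting material
11 | (E)-1-(5-bromo-2-methylphenyl)-2-(guaiazulen-3-yl)but-2-en-1-one (present as its AlCl3 complex; not isolated) | C/C=C(/C(=O)c1cc(Br)ccc1C)c1cc(C)c2cc(C(C)C)ccc(C)c1-2 | intermediate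
12 | rac-trans-4-bromo-2-(guaiazulen-3-yl)-3,7-dimethylindan-1-one (C2 azulenyl and C3 methyl on opposite faces; one enantiomer drawn) | C[C@H]1[C@H](c2cc(C)c3cc(C(C)C)ccc(C)c2-3)C(=O)c2c(C)ccc(Br)c21 | intermediate
13 | rac-{[7-bromo-2-(guaiazulen-3-yl)-1,4-dimethyl-1H-inden-3-yl]oxy}trimethylsilane (one enantiomer drawn) | C[C@H]1C(c2cc(C)c3cc(C(C)C)ccc(C)c2-3)=C(O[Si](C)(C)C)c2c(C)ccc(Br)c21 | intermediate
14 | 4-bromo-2-(guaiazulen-3-yl)-3,7-dimethyl-1H-inden-1-one | CC1=C(c2cc(C)c3cc(C(C)C)ccc(C)c2-3)C(=O)c2c(C)ccc(Br)c21 | intermediate
15 | 2-(guaiazulen-3-yl)-3,7-dimethyl-1-oxo-1H-indene-4-carbaldehyde (achiral) | CC1=C(c2cc(C)c3cc(C(C)C)ccc(C)c2-3)C(=O)c2c(C)ccc(C=O)c21 | target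

Total step count: 8. Longest linear sequence: 8 steps (1 to 15).

Steps most likely to fail

Step 5 is the riskiest. Acylation could take place beside bromine, bromine could migrate on ring A under AlCl3, or the azulene could degrade during the heating needed to force closure onto a halogen-flanked carbon. The fallback sets out from acid chloride 9 and returns at indanone 12. Compound 9 is treated with MeNHOMe·HCl and Et3N (CH2Cl2, 0 °C) to give (E)-2-(guaiazulen-3-yl)-N-methoxy-N-methylbut-2-enamide F1. Commercial 4-bromo-2-iodotoluene (Cc1ccc(Br)cc1I) undergoes selective iodine–magnesium exchange with iPrMgCl·LiCl (THF, −20 °C) to (5-bromo-2-methylphenyl)magnesium chloride F2, which adds to F1 and should deliver ketone 11, now isolated. Compound 11 is then cyclised in a separate Nazarov step with CF3SO3H in CH2Cl2 (0 °C to rt), a Brønsted acid that cannot shift the halogen, to give 12. The C1–C7a regiochemistry is then fixed by the halogen pattern of the aryl donor and no longer by electrophilic substitution.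

Step 7 comes next. Transmetalation and β-hydride elimination could be slow at the crowded, fully substituted enolate carbon, the zerovalent palladium released could insert into the C4–Br bond, or the silyl enol ether could hydrolyse back to the ketone. The fallback sets out from silyl enol ether 13 and returns at indenone 14. PhSeCl (CH2Cl2, −78 °C) should selenenylate C2 from the face opposite the C3 methyl group to give rac-4-bromo-2-(guaiazulen-3-yl)-3,7-dimethyl-2-(phenylselanyl)indan-1-one F3. Oxidation with H2O2 and pyridine (CH2Cl2, 0 °C) gives rac-4-bromo-2-(guaiazulen-3-yl)-3,7-dimethyl-2-(phenylseleninyl)indan-1-one F4, which is not isolated and should undergo selenoxide syn elimination with the cis C3–H to 14, with no palladium present.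

Step 1 is third. Carbene dimerisation, or cyclopropanation and ring expansion of the seven-membered ring, could outrun attack at C3, which is hindered by the peri C4 methyl group. The fallback sets out from guaiazulene 1 and returns at enoate 7, replacing steps 1 and 2. Compound 1 is acylated at C3 with ethyl chlorooxoacetate (pyridine, CH2Cl2, 0 °C, no Lewis acid) to give ethyl 2-(guaiazulen-3-yl)-2-oxoacetate F5. EtMgBr (THF, −78 °C) adds to the ketone carbonyl to give racemic ethyl 2-(guaiazulen-3-yl)-2-hydroxybutanoate F6. Acid-catalysed dehydration (cat. TsOH, toluene, rt to 50 °C) through the azulenyl-stabilised cation should give 7.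

Further compounds
F1 | step 5 | (E)-2-(guaiazulen-3-yl)-N-methoxy-N-methylbut-2-enamide | C/C=C(/C(=O)N(C)OC)c1cc(C)c2cc(C(C)C)ccc(C)c1-2
F2 | step 5 | (5-bromo-2-methylphenyl)magnesium chloride (LiCl complex) | Cc1ccc(Br)cc1[Mg]Cl
F3 | step 7 | rac-4-bromo-2-(guaiazulen-3-yl)-3,7-dimethyl-2-(phenylselanyl)indan-1-one (selenium trans to the C3 methyl; one enantiomer drawn) | C[C@H]1[C@@]([Se]c2ccccc2)(c2cc(C)c3cc(C(C)C)ccc(C)c2-3)C(=O)c2c(C)ccc(Br)c21
F4 | step 7 | rac-4-bromo-2-(guaiazulen-3-yl)-3,7-dimethyl-2-(phenylseleninyl)indan-1-one (selenium configuration not defined) | C[C@H]1[C@@]([Se](=O)c2ccccc2)(c2cc(C)c3cc(C(C)C)ccc(C)c2-3)C(=O)c2c(C)ccc(Br)c21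
F5 | step 1 | ethyl 2-(guaiazulen-3-yl)-2-oxoacetate | CCOC(=O)C(=O)c1cc(C)c2cc(C(C)C)ccc(C)c1-2
F6 | step 1 | ethyl 2-(guaiazulen-3-yl)-2-hydroxybutanoate (racemic) | CCOC(=O)C(O)(CC)c1cc(C)c2cc(C(C)C)ccc(C)c1-2
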